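The dihydropyranone ring (ring C) is disconnected at the aryl ether bond O1–C8a instead of the usual O1–C2 bond. C8a of ring A sits ortho to the C4 carbonyl, so an ortho-bromo aryl ketone is activated for palladium-catalysed C–O coupling, and the C2–O1 bond at the only stereocentre is never broken. The precursor is thus an open-chain (S)-β-hydroxy ketone, made by an asymmetric Mukaiyama aldol between the enol silane of 6-bromo-2,3,4-trimethoxyacetophenone and O-benzylvanillin. One intramolecular etherification closes ring C with retention at C2, bypassing the reversible oxa-Michael manifold in which flavanones racemise; hydrogenolysis then releases the 4'-phenol.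

Key step: step 4

Remark on numbering: flavanone numbering is used (O1, C2, C3, C4, C4a, C5 to C8, C8a; ring A is the benzo ring, ring B the 2-aryl group, ring C the heterocycle). The target is the (2S) enantiomer.

Assumption: the (S,S)-bisphosphoramide is taken as the catalyst enantiomer that directs Si-face addition to aromatic aldehydes (the (R,R)-form adding to the Re face). If a trial shows the opposite sense, its antipode is used and nothing else changes.

Step 1
Reactants: 1 5-bromo-1,2,3-trimethoxybenzene
Product: 2 1-(6-bromo-2,3,4-trimethoxyphenyl)ethan-1-one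
Conditions: AcCl, SnCl4, CH2Cl2, −10 °C to rt
Reagents that add atoms: acetyl chloride CC(=O)Cl
Why: Friedel–Crafts acylation: the two open positions of 1 are equivalent and each is ortho and para to methoxy groups, so a single ketone forms, and SnCl4 at low temperature is mild enough to spare the methoxy group next to the new carbonyl from chelation-assisted cleavage.

Step 2
Reactants: 2 1-(6-bromo-2,3,4-trimethoxyphenyl)ethan-1-one
Product: 3 {[1-(6-bromo-2,3,4-trimethoxyphenyl)ethenyl]oxy}trimethylsilane
Conditions: TMSOTf, Et3N, CH2Cl2, 0 °C
Reagents that add atoms: trimethylsilyl trifluoromethanesulfonate C[Si](C)(C)OS(=O)(=O)C(F)(F)F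
Why: Soft enolisation and O-silylation of a methyl ketone with TMSOTf/Et3N gives the only possible enol silane and avoids strong amide bases that could metalate the ring position between bromine and methoxy.

Step 3
Reactants: 3 {[1-(6-bromo-2,3,4-trimethoxyphenyl)ethenyl]oxy}trimethylsilane; 4 4-(benzyloxy)-3-methoxybenzaldehyde (O-benzylvanillin)
Product: 6 (3S)-3-[4-(benzyloxy)-3-methoxyphenyl]-1-(6-bromo-2,3,4-trimethoxyphenyl)-3-hydroxypropan-1-one, via trichlorosilyl aldolate 5 (not isolated)
Conditions: SiCl4 (1.5 equiv), (S,S)-bisphosphoramide (5 mol %; two N,N'-dimethyl-1,1'-binaphthyl-2,2'-diamine phosphoramide units linked through N,N'-dimethylpentane-1,5-diamine), iPr2NEt (10 mol %), CH2Cl2, −78 °C; then aq. KF/NaHCO3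
Reagents that add atoms: none
Why: Mukaiyama aldol addition under Lewis-base-activated SiCl4: the chiral bisphosphoramide-bound trichlorosilyl cation binds the aldehyde and exposes its Si face to the enol silane, so the C2 carbinol stereocentre is set as S by catalyst control, and buffered fluoride work-up hydrolyses the silyl aldolate without acid that would ionise the electron-rich benzylic alcohol.

Step 4
Reactants: 6 (3S)-3-[4-(benzyloxy)-3-methoxyphenyl]-1-(6-bromo-2,3,4-trimethoxyphenyl)-3-hydroxypropan-1-one
Product: 7 (2S)-2-[4-(benzyloxy)-3-methoxyphenyl]-5,6,7-trimethoxy-2,3-dihydro-4H-chromen-4-one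
Conditions: Pd(OAc)2 (5 mol %), racemic 2-(di-tert-butylphosphino)-1,1'-binaphthyl (6 mol %), K3PO4 (1.5 equiv), toluene, 70 °C
Reagents that add atoms: none
Why: Oxidative addition of zerovalent palladium into the C8a–Br bond, which the ortho C4 carbonyl activates, is followed by binding and K3PO4 deprotonation of the C2 hydroxyl and by C–O reductive elimination through a seven-membered palladacycle, which forms O1–C8a. The closest known reaction type is the Buchwald–Hartwig intramolecular etherification of aryl bromides with tethered secondary alcohols that gives 2-substituted chromans. Ring C is closed as a six-membered ring in an exo mode by reductive elimination, the C4–C3–C2 tether fixing attack at C8a. No stereocentre is created: C2 keeps the S configuration from step 3 because its own C–O bond is never broken. The step needs chemoselectivity for C–O coupling over retro-aldol, dehydration to the chalcone and β-hydride elimination; this should be secured by the weak, insoluble base in toluene, the bulky di-tert-butylphosphine that speeds reductive elimination from an electron-poor ortho-acyl aryl palladium, and the twisted, doubly ortho-substituted ketone whose α-hydrogens are only weakly acidified.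

Step 5
Reactants: 7 (2S)-2-[4-(benzyloxy)-3-methoxyphenyl]-5,6,7-trimethoxy-2,3-dihydro-4H-chromen-4-one
Product: 8 Agecorynin E, (2S)-2-(4-hydroxy-3-methoxyphenyl)-5,6,7-trimethoxy-2,3-dihydro-4H-chromen-4-one
Conditions: H2 (1 atm), 10% Pd/C, EtOAc, rt
Reagents that add atoms: none
Why: Hydrogenolysis of the benzyl aryl ether over palladium is neutral, so the 4'-phenol is freed without the base that would open ring C through a quinone methide and racemise C2, and the aryl ketone and methoxy groups should be untouched at one atmosphere.

Compound list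
1 | 5-bromo-1,2,3-trimethoxybenzene | COc1cc(Br)cc(OC)c1OC | starting material
2 | 1-(6-bromo-2,3,4-trimethoxyphenyl)ethan-1-one | CC(=O)c1c(Br)cc(OC)c(OC)c1OC | intermediate
3 | {[1-(6-bromo-2,3,4-trimethoxyphenyl)ethenyl]oxy}trimethylsilane | C=C(O[Si](C)(C)C)c1c(Br)cc(OC)c(OC)c1OC | intermediate
4 | 4-(benzyloxy)-3-methoxybenzaldehyde | O=Cc1ccc(OCc2ccccc2)c(OC)c1 | starting material
5 | trichlorosilyl aldolate, the O-trichlorosilyl ether of 6 | Cl[Si](Cl)(Cl)O[C@@H](CC(=O)c1c(Br)cc(OC)c(OC)c1OC)c1ccc(OCc2ccccc2)c(OC)c1 | intermediate
6 | (3S)-3-[4-(benzyloxy)-3-methoxyphenyl]-1-(6-bromo-2,3,4-trimethoxyphenyl)-3-hydroxypropan-1-one | O[C@@H](CC(=O)c1c(Br)cc(OC)c(OC)c1OC)c1ccc(OCc2ccccc2)c(OC)c1 | intermediate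
7 | (2S)-2-[4-(benzyloxy)-3-methoxyphenyl]-5,6,7-trimethoxy-2,3-dihydro-4H-chromen-4-one | COc1cc([C@@H]2CC(=O)c3c(cc(OC)c(OC)c3OC)O2)ccc1OCc1ccccc1 | intermediate
8 | Agecorynin E, (2S)-2-(4-hydroxy-3-methoxyphenyl)-5,6,7-trimethoxy-2,3-dihydro-4H-chromen-4-one | COc1cc([C@@H]2CC(=O)c3c(cc(OC)c(OC)c3OC)O2)ccc1O | target

Total step count: 5. Longest linear sequence: 5 steps (1 to 2 to 3 to 6 to 7 to 8).

Steps most likely to fail

Step 4. Under base and heat the aldol may undergo retro-aldol cleavage (loss of configuration) or dehydration to the chalcone faster than C–O reductive elimination. β-Hydride elimination from the palladium alkoxide may also lead to debromination. The fallback sets out from 6 and removes the enolisable carbonyl before the ring closure. Evans–Saksena reduction (Me4NBH(OAc)3, MeCN/AcOH, −20 °C) should give the anti diol, (1S,3S)-3-[4-(benzyloxy)-3-methoxyphenyl]-1-(6-bromo-2,3,4-trimethoxyphenyl)propane-1,3-diol F1. Copper-catalysed intramolecular Ullmann etherification (CuI, 3,4,7,8-tetramethyl-1,10-phenanthroline, Cs2CO3, toluene, 100 °C) then closes the same O1–C8a bond. Only the C2 hydroxyl can reach C8a in a six-membered ring, and copper alkoxides tolerate the free C4 carbinol. This should give (2S,4S)-2-[4-(benzyloxy)-3-methoxyphenyl]-5,6,7-trimethoxy-3,4-dihydro-2H-chromen-4-ol F2. Dess–Martin oxidation of the C4 carbinol (CH2Cl2, rt) comes back to the route at 7.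

Step 3. Facial discrimination at the aldehyde may be insufficient, the sense of induction may be opposite to that assumed, or the hindered enol silane may add sluggishly. The fallback sets out from 2 and 4 and fixes the stereocentre by epoxidation instead. Claisen–Schmidt condensation (Ba(OH)2, EtOH, rt) should give (E)-3-[4-(benzyloxy)-3-methoxyphenyl]-1-(6-bromo-2,3,4-trimethoxyphenyl)prop-2-en-1-one F3. Juliá–Colonna epoxidation (poly-D-leucine, urea–hydrogen peroxide, DBU, THF, rt) should give [(2S,3R)-3-[4-(benzyloxy)-3-methoxyphenyl]oxiran-2-yl](6-bromo-2,3,4-trimethoxyphenyl)methanone F4. Reductive cleavage of the Cα–O bond with sodium phenylselenide (PhSeSePh, NaBH4, AcOH, EtOH, 0 °C), which leaves the aryl bromide and the Cβ–O bond alone, comes back to the route at 6.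

Step 1. The Lewis acid may cleave the methoxy group ortho to the new acetyl group through chelation, or acylation of the bromine-deactivated ring may stall. The fallback sets out from 1 and replaces electrophilic substitution by directed ortho-lithiation at the position between bromine and methoxy (LDA, THF, −78 °C), followed by a quench with N-methoxy-N-methylacetamide. This comes back to the route at 2 directly (no new compound, F0).

Further compounds
F1 | step 4 | (1S,3S)-3-[4-(benzyloxy)-3-methoxyphenyl]-1-(6-bromo-2,3,4-trimethoxyphenyl)propane-1,3-diol | O[C@@H](C[C@H](O)c1c(Br)cc(OC)c(OC)c1OC)c1ccc(OCc2ccccc2)c(OC)c1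
F2 | step 4 | (2S,4S)-2-[4-(benzyloxy)-3-methoxyphenyl]-5,6,7-trimethoxy-3,4-dihydro-2H-chromen-4-ol | COc1cc([C@@H]2C[C@H](O)c3c(cc(OC)c(OC)c3OC)O2)ccc1OCc1ccccc1
F3 | step 3 | (E)-3-[4-(benzyloxy)-3-methoxyphenyl]-1-(6-bromo-2,3,4-trimethoxyphenyl)prop-2-en-1-one | O=C(/C=C/c1ccc(OCc2ccccc2)c(OC)c1)c1c(Br)cc(OC)c(OC)c1OC
F4 | step 3 | [(2S,3R)-3-[4-(benzyloxy)-3-methoxyphenyl]oxiran-2-yl](6-bromo-2,3,4-trimethoxyphenyl)methanone | O=C([C@H]1O[C@@H]1c1ccc(OCc2ccccc2)c(OC)c1)c1c(Br)cc(OC)c(OC)c1OC
F0 | step 1 | none | none
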